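**Strategy.** The route rests on cutting the bond between ring carbon C2 (the O1–CH carbon next to C3H2) and C2', the chlorine-bearing quaternary carbon of the side chain. A Lewis-acid-mediated C-glycosylation joins a ring oxocarbenium ion (O1=C2), generated from a 2-acetoxy-3,6-dihydro-2H-pyran that already carries the C4=C5 alkene and CHBr2 at C6, with the tetrasubstituted silyl ketene acetal of methyl 2-chloropropanoate. In one operation it forms the C2–C2' bond, the tertiary C–Cl centre and the 2,6-trans ring relationship, both relayed from C6, which is set by Sharpless kinetic resolution. The feature exploited is the acetal-level carbon C2 of the dihydropyran ring, flanked by O1 and shielded on one face by the C6 substituent.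

Key step: step 7

Remark on the chemistry: ring atoms are numbered O1, C2 (bears the side chain), C3H2, C4=C5(CH3), C6 (bears CHBr2); C2' is the chlorine-bearing carbon of the side chain. Methyl 2-chloropropanoate is used as the racemate, since its stereocentre is erased on enolisation.

Step 1
Reactants: 1 dibromomethane; 2 methacrolein (2-methylprop-2-enal)
Product: 4 rac-1,1-dibromo-3-methylbut-3-en-2-ol, via dibromomethyllithium 3 (not isolated)
Conditions: LDA, THF, −78 °C; then 2, −78 °C; AcOH quench at −78 °C
Reagents that add atoms: none
Why: Deprotonation of CH2Br2 gives the lithium carbenoid, which adds 1,2 to the aldehyde (carbenoid carbonyl addition); the cold acidic quench should stop the bromohydrin alkoxide from closing to a bromo-epoxide, and the new centre forms racemic.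

Step 2
Reactants: 4 rac-1,1-dibromo-3-methylbut-3-en-2-ol
Product: 5 (2S)-1,1-dibromo-3-methylbut-3-en-2-ol (recovered enantiomer)
Conditions: Ti(OiPr)4, L-(+)-DIPT, t-BuOOH (0.6 equiv), 4 Å MS, CH2Cl2, −20 °C
Reagents that add atoms: none
Why: Sharpless kinetic resolution: with L-(+)-tartrate the enantiomer whose CHBr2 group points away from the delivered oxygen is epoxidised fast, so the enantiomer with CHBr2 on the reagent face should be recovered; it is (S) because CHBr2 outranks isopropenyl.

Step 3
Reactants: 5 (2S)-1,1-dibromo-3-methylbut-3-en-2-ol; 6 but-3-enoic acid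
Product: 7 (2S)-1,1-dibromo-3-methylbut-3-en-2-yl but-3-enoate
Conditions: DCC, DMAP (cat.), CH2Cl2, 0 °C
Reagents that add atoms: none
Why: Steglich esterification at the oxygen leaves the stereocentre untouched, and low temperature with little DMAP should keep the β,γ-alkene out of conjugation.

Step 4
Reactants: 7 (2S)-1,1-dibromo-3-methylbut-3-en-2-yl but-3-enoate
Product: 8 (6S)-6-(dibromomethyl)-5-methyl-3,6-dihydro-2H-pyran-2-one
Conditions: Grubbs II (5 mol %), 1,4-benzoquinone (10 mol %), CH2Cl2 (5 mM), 40 °C
Reagents that add atoms: none
Why: Ring-closing metathesis of the terminal alkene onto the 1,1-disubstituted alkene should give the six-membered lactone with the trisubstituted C4=C5 bond, driven by loss of ethylene; benzoquinone suppresses Ru–H alkene migration.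

Step 5
Reactants: 8 (6S)-6-(dibromomethyl)-5-methyl-3,6-dihydro-2H-pyran-2-one
Product: 10 (6S)-6-(dibromomethyl)-5-methyl-3,6-dihydro-2H-pyran-2-yl acetate (both C2 epimers), via diisobutylaluminium lactolate 9 (not isolated)
Conditions: DIBAL-H (1.1 equiv), CH2Cl2, −78 °C; then pyridine, DMAP, Ac2O, −78 → 0 °C
Reagents that add atoms: acetic anhydride CC(=O)OC(C)=O
Why: Reductive acetylation: the tetrahedral aluminium hemiacetal is trapped by acetylation before it can open, and the C2 configuration does not matter because step 7 erases it.

Step 6
Reactants: 11 methyl 2-chloropropanoate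
Product: 13 2-chloro-1-methoxy-1-(trimethylsilyloxy)prop-1-ene (E/Z mixture), via lithium ester enolate 12 (not isolated)
Conditions: LDA, TMSCl (internal quench), THF, −78 °C; distillation
Reagents that add atoms: chlorotrimethylsilane C[Si](C)(C)Cl
Why: Ester enolate O-silylation in the presence of TMSCl should trap the α-chloro enolate before Darzens-type self-condensation; the geometry matters little because both substituents on the acetal carbon are oxygen.

Step 7
Reactants: 10 (6S)-6-(dibromomethyl)-5-methyl-3,6-dihydro-2H-pyran-2-yl acetate; 13 2-chloro-1-methoxy-1-(trimethylsilyloxy)prop-1-ene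
Product: 15 methyl (2R)-2-chloro-2-[(2S,6S)-6-(dibromomethyl)-5-methyl-3,6-dihydro-2H-pyran-2-yl]propanoate, via oxocarbenium triflate 14 (not isolated)
Conditions: TMSOTf (20 mol %), CH2Cl2, −78 °C
Reagents that add atoms: none
Why: TMSOTf ionises the anomeric acetate to the ring oxocarbenium ion O1=C2 (14), the nucleophilic carbon of 13 adds to C2, and transfer of the silyl group to acetate regenerates the Lewis acid. The closest known reaction type is the Mukaiyama-type C-glycosylation of lactol acetates with tetrasubstituted silyl ketene acetals; no ring is closed. C2 is controlled by C6: the nucleophile should enter on the ring face opposite the CHBr2 group, so that the half-chair product forms with the new bond pseudoaxial and CHBr2 pseudoequatorial, which is the 2,6-trans arrangement. C2' is controlled by the relative topicity of an open synclinal transition state in which the C–Cl bond, the smallest and most polarisable of the three groups, lies over the ring between O1 and C3, the ketene acetal carbon is gauche to O1 and the methyl group points outward anti to O1; this arrangement leads to the (2'R) centre. The step needs the addition to outrun loss of a C3 proton from the cation (which would give a 2H-pyran), and the high nucleophilicity of the ketene acetal at −78 °C is expected to secure this.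

Step 8
Reactants: 15 methyl (2R)-2-chloro-2-[(2S,6S)-6-(dibromomethyl)-5-methyl-3,6-dihydro-2H-pyran-2-yl]propanoate
Product: 16 (2S)-2-chloro-2-[(2S,6S)-6-(dibromomethyl)-5-methyl-3,6-dihydro-2H-pyran-2-yl]propan-1-ol
Conditions: DIBAL-H (2.5 equiv), CH2Cl2, −78 → −40 °C; Rochelle salt work-up
Reagents that add atoms: none
Why: Hydride reduction of the ester to the primary alcohol should leave the alkyl bromides, the tertiary chloride and all stereocentres untouched; the C2' descriptor changes to S by CIP priority only.

Step 9
Reactants: 16 (2S)-2-chloro-2-[(2S,6S)-6-(dibromomethyl)-5-methyl-3,6-dihydro-2H-pyran-2-yl]propan-1-ol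
Product: 18 (2S,6S)-6-(dibromomethyl)-2-[(2R)-1,2-dichloropropan-2-yl]-5-methyl-3,6-dihydro-2H-pyran, via primary triflate 17 (not isolated)
Conditions: Tf2O, 2,6-lutidine, CH2Cl2, −78 °C; then n-Bu4NCl, −78 °C → rt
Reagents that add atoms: tetrabutylammonium chloride CCCC[N+](CCCC)(CCCC)CCCC.[Cl-]
Why: The neopentyl-type alcohol is activated as its triflate and displaced by chloride in an SN2 reaction at the CH2 carbon only, so no stereocentre is involved; the C2' descriptor returns to R by CIP priority.

**Compound list**

1 | dibromomethane | BrCBr | starting material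
2 | methacrolein (2-methylprop-2-enal) | CC(=C)C=O | starting material
3 | dibromomethyllithium | [Li]C(Br)Br | intermediate
4 | rac-1,1-dibromo-3-methylbut-3-en-2-ol | CC(=C)C(O)C(Br)Br | intermediate
5 | (2S)-1,1-dibromo-3-methylbut-3-en-2-ol | O[C@@H](C(C)=C)C(Br)Br | intermediate
6 | but-3-enoic acid | OC(=O)CC=C | starting material
7 | (2S)-1,1-dibromo-3-methylbut-3-en-2-yl but-3-enoate | C=CCC(=O)O[C@@H](C(C)=C)C(Br)Br | intermediate
8 | (6S)-6-(dibromomethyl)-5-methyl-3,6-dihydro-2H-pyran-2-one | O=C1CC=C(C)[C@@H](C(Br)Br)O1 | intermediate
9 | diisobutylaluminium (6S)-6-(dibromomethyl)-5-methyl-3,6-dihydro-2H-pyran-2-olate | CC(C)C[Al](CC(C)C)OC1CC=C(C)[C@@H](C(Br)Br)O1 | intermediate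
10 | (6S)-6-(dibromomethyl)-5-methyl-3,6-dihydro-2H-pyran-2-yl acetate (both C2 epimers) | CC(=O)OC1CC=C(C)[C@@H](C(Br)Br)O1 | intermediate
11 | methyl 2-chloropropanoate (racemic) | COC(=O)C(C)Cl | starting material
12 | lithium enolate of methyl 2-chloropropanoate | COC(O[Li])=C(C)Cl | intermediate
13 | 2-chloro-1-methoxy-1-(trimethylsilyloxy)prop-1-ene (E/Z mixture) | COC(O[Si](C)(C)C)=C(C)Cl | intermediate
14 | (6S)-6-(dibromomethyl)-5-methyl-3,6-dihydropyran-1-ium (ring oxocarbenium ion, O1=C2) triflate | CC1=CCC=[O+][C@@H]1C(Br)Br.[O-]S(=O)(=O)C(F)(F)F | intermediate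
15 | methyl (2R)-2-chloro-2-[(2S,6S)-6-(dibromomethyl)-5-methyl-3,6-dihydro-2H-pyran-2-yl]propanoate | CC1=CC[C@@H]([C@@](C)(Cl)C(=O)OC)O[C@@H]1C(Br)Br | intermediate
16 | (2S)-2-chloro-2-[(2S,6S)-6-(dibromomethyl)-5-methyl-3,6-dihydro-2H-pyran-2-yl]propan-1-ol | CC1=CC[C@@H]([C@@](C)(Cl)CO)O[C@@H]1C(Br)Br | intermediate
17 | (2S)-2-chloro-2-[(2S,6S)-6-(dibromomethyl)-5-methyl-3,6-dihydro-2H-pyran-2-yl]propyl trifluoromethanesulfonate | CC1=CC[C@@H]([C@@](C)(Cl)COS(=O)(=O)C(F)(F)F)O[C@@H]1C(Br)Br | intermediate
18 | (2S,6S)-6-(dibromomethyl)-2-[(2R)-1,2-dichloropropan-2-yl]-5-methyl-3,6-dihydro-2H-pyran | CC1=CC[C@@H]([C@@](C)(Cl)CCl)O[C@@H]1C(Br)Br | target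

**Step count.** Total: 9 steps. Longest linear sequence: 8 steps (steps 1–5 and 7–9); step 6 is a one-step branch.

**Steps most likely to fail**

Step 7. The nucleophile may add with poor facial selectivity on its own prochiral carbon, giving the wrong relative topicity at C2'. The cation may also lose a C3 proton before it is captured. The fallback separates bond formation from the setting of C2'. It sets out from lactol acetate 10: TMSOTf-mediated addition of (Z)-trimethyl(prop-1-en-1-yloxy)silane should give the trans aldehyde 2-[(2S,6S)-6-(dibromomethyl)-5-methyl-3,6-dihydro-2H-pyran-2-yl]propanal F1, whose C2' configuration is of no consequence. Enamine-mediated α-chlorination of F1 with N-chlorosuccinimide and a chiral amine catalyst would then install the chlorine under catalyst control, giving (2R)-2-chloro-2-[(2S,6S)-6-(dibromomethyl)-5-methyl-3,6-dihydro-2H-pyran-2-yl]propanal F2. Reduction of F2 with NaBH4 comes back to the route at alcohol 16.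

Step 9. Substitution at the neopentyl-type carbon may be slow, which would let the neighbouring tertiary chlorine participate through a chloriranium ion and scramble C2', or let elimination compete. The fallback replaces the direct displacement by two inversions at C2'. It sets out from alcohol 16: K2CO3 in MeOH should close the chlorohydrin, with inversion at C2', to (2S,6S)-6-(dibromomethyl)-5-methyl-2-[(2R)-2-methyloxiran-2-yl]-3,6-dihydro-2H-pyran F3. Deoxydichlorination of F3 with Ph3PCl2 in CH2Cl2 would open the epoxide at the tertiary carbon with a second inversion and replace the primary C–O bond, coming back to the route at target 18.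

Step 2. Epoxidation of the electron-poor alkene may be slow and the rate difference between the enantiomers small, so that the recovered alcohol is not enantiopure at an acceptable conversion. The fallback replaces resolution by asymmetric reduction. It sets out from racemic alcohol 4: Dess–Martin oxidation should give 1,1-dibromo-3-methylbut-3-en-2-one F4. Enantioselective reduction of F4, with a ketoreductase chosen for the (S)-alcohol or by Corey–Bakshi–Shibata reduction, comes back to the route at alcohol 5 without losing half the material.

**Further compounds**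

F1 | step 7 | 2-[(2S,6S)-6-(dibromomethyl)-5-methyl-3,6-dihydro-2H-pyran-2-yl]propanal | CC1=CC[C@@H](C(C)C=O)O[C@@H]1C(Br)Br
F2 | step 7 | (2R)-2-chloro-2-[(2S,6S)-6-(dibromomethyl)-5-methyl-3,6-dihydro-2H-pyran-2-yl]propanal | CC1=CC[C@@H]([C@@](C)(Cl)C=O)O[C@@H]1C(Br)Br
F3 | step 9 | (2S,6S)-6-(dibromomethyl)-5-methyl-2-[(2R)-2-methyloxiran-2-yl]-3,6-dihydro-2H-pyran | CC1=CC[C@@H]([C@]2(C)OC2)O[C@@H]1C(Br)Br
F4 | step 2 | 1,1-dibromo-3-methylbut-3-en-2-one | CC(=C)C(=O)C(Br)Br
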